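## Retrosynthetic overview
1. C2–aryl bond: the (2S)-flavanone comes from 5,6,7-trimethoxychromone and 3,4,5-trimethoxyphenylboronic acid. The only stereocentre is set last, by face-selective 1,4-arylation, after all hot or basic operations.
2. O1–C8a and C4–C4a bonds: the chromone comes from 3,4,5-trimethoxybenzyne and (E)-3-ethoxyacrylic acid in one flask. The sequence is carboxylate addition, four-ring closure and opening (a C–O insertion), oxa-Michael closure, then loss of ethoxide.
3. The aryne comes from an ortho-silylaryl triflate, made from 2-bromo-3,4,5-trimethoxyphenol, made from 3,4,5-trimethoxyphenol.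
4. Ring order: rings A and B are bought. In the key flask the four-membered benzoxete ring closes first and is used up in the acyl shift, and the six-membered ring C closes directly after it.

Assumption: flavanone numbering is used (O1, C2, C3, C4, C4a, C5–C8, C8a), and the given SMILES reads as (2S). The (R)-ligand in step 4 is assigned by analogy: the (S)-ligand gives (R)-configured products with cyclic enones. The sense is checked on the product by optical rotation and CD.

## Route

Step 1
Reactants: 1 3,4,5-trimethoxyphenol
Product: 2 2-bromo-3,4,5-trimethoxyphenol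
Conditions: NBS (1.0 equiv), CH2Cl2, −78 °C to 0 °C
Reagents that add atoms: N-bromosuccinimide, O=C1CCC(=O)N1Br
Why: Electrophilic aromatic bromination works because the two free positions of 1 are equivalent and strongly activated (ortho to OH, para to OMe), so one equivalent of NBS at low temperature gives the 2-bromide; no stereocentre is involved.

Step 2
Reactants: 2 2-bromo-3,4,5-trimethoxyphenol
Product: 5 3,4,5-trimethoxy-2-(trimethylsilyl)phenyl trifluoromethanesulfonate, via silyl ether 3 (not isolated), via lithium silylphenolate 4 (not isolated)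
Conditions: (Me3Si)2NH, THF, 70 °C, then evaporate; n-BuLi, THF, −78 °C; Tf2O, −78 °C to rt
Reagents that add atoms: hexamethyldisilazane, C[Si](C)(C)N[Si](C)(C)C; trifluoromethanesulfonic anhydride, O=S(=O)(OS(=O)(=O)C(F)(F)F)C(F)(F)F
Why: O-silylation, bromine–lithium exchange and a 1,3 O→C silyl shift (retro-Brook rearrangement) place SiMe3 between the oxygen and the neighbouring OMe, and Tf2O traps the freed phenolate to give a Kobayashi-type aryne precursor.

Step 3 (key step)
Reactants: 5 3,4,5-trimethoxy-2-(trimethylsilyl)phenyl trifluoromethanesulfonate; 6 (E)-3-ethoxyacrylic acid (1.2 equiv)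
Product: 11 5,6,7-trimethoxy-4H-chromen-4-one, via aryne 7 (not isolated), via benzoxetolate 8 (not isolated), via acylphenolate 9 (not isolated), via ethoxychromanone enolate 10 (not isolated)
Conditions: CsF (4 equiv), THF, 125 °C, sealed tube
Reagents that add atoms: none
Why: Proposed new method: fluoride-induced 1,2-elimination gives aryne 7, whose distortion by the flanking OMe sends the carboxylate oxygen of 6 to the aryne carbon remote from OMe (future C8a); the resulting ortho aryl anion (future C4a) closes onto the ester C=O to the four-membered benzoxetolate 8, which opens to acylphenolate 9 (net aryne insertion into the acid C–O bond), and 9 closes ring C by 6-endo oxa-Michael addition to 10 and expels ethoxide; the closest known reaction type is the aryne C–O insertion of crotonic or cinnamic acids that ends in chroman-4-ones, so only the β-ethoxy leaving group that carries the product on to the chromone is new; no stereocentre is formed.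

Step 4
Reactants: 11 5,6,7-trimethoxy-4H-chromen-4-one; 12 3,4,5-trimethoxyphenylboronic acid (2 equiv)
Product: 13 (2S)-5,6,7-trimethoxy-2-(3,4,5-trimethoxyphenyl)-2,3-dihydro-4H-chromen-4-one
Conditions: Pd(OCOCF3)2 (5 mol %), (R)-t-BuPyOx [(R)-4-tert-butyl-2-(pyridin-2-yl)-4,5-dihydrooxazole] (6 mol %), NH4PF6 (30 mol %), H2O (5 equiv), ClCH2CH2Cl, 60 °C
Reagents that add atoms: none
Why: In this enantioselective Pd-catalysed conjugate addition of an arylboronic acid, the cationic aryl complex of divalent palladium bearing the pyridine–oxazoline inserts C2=C3 of 11 on the face left open by the tert-butyl group, which sets C2 as (S), and water protonates the palladium enolate under base-free conditions that neither open ring C nor racemise C2.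

## Compound list
1 | 3,4,5-trimethoxyphenol | COc1cc(O)cc(OC)c1OC | starting material
2 | 2-bromo-3,4,5-trimethoxyphenol | COc1cc(O)c(Br)c(OC)c1OC | intermediate
3 | (2-bromo-3,4,5-trimethoxyphenoxy)trimethylsilane | COc1cc(O[Si](C)(C)C)c(Br)c(OC)c1OC | intermediate
4 | lithium 3,4,5-trimethoxy-2-(trimethylsilyl)phenolate | COc1cc([O-])c([Si](C)(C)C)c(OC)c1OC.[Li+] | intermediate
5 | 3,4,5-trimethoxy-2-(trimethylsilyl)phenyl trifluoromethanesulfonate | COc1cc(OS(=O)(=O)C(F)(F)F)c([Si](C)(C)C)c(OC)c1OC | intermediate
6 | (E)-3-ethoxyacrylic acid | CCO/C=C/C(=O)O | starting material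
7 | 1,2-didehydro-3,4,5-trimethoxybenzene (3,4,5-trimethoxybenzyne) | COC1=C(OC)C(OC)=CC#C1 | intermediate
8 | caesium 2-[(E)-2-ethoxyethenyl]-3,4,5-trimethoxy-2H-1-benzoxet-2-olate (racemic, transient) | CCO/C=C/C1([O-])Oc2cc(OC)c(OC)c(OC)c12.[Cs+] | intermediate
9 | caesium 2-[(E)-3-ethoxyprop-2-enoyl]-3,4,5-trimethoxyphenolate | CCO/C=C/C(=O)c1c([O-])cc(OC)c(OC)c1OC.[Cs+] | intermediate
10 | caesium 2-ethoxy-5,6,7-trimethoxy-2H-chromen-4-olate (racemic, transient) | CCOC1C=C([O-])c2c(O1)cc(OC)c(OC)c2OC.[Cs+] | intermediate
11 | 5,6,7-trimethoxy-4H-chromen-4-one | COc1cc2occc(=O)c2c(OC)c1OC | intermediate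
12 | 3,4,5-trimethoxyphenylboronic acid | COc1cc(B(O)O)cc(OC)c1OC | starting material
13 | (2S)-5,6,7-trimethoxy-2-(3,4,5-trimethoxyphenyl)-2,3-dihydro-4H-chromen-4-one | COc1cc([C@@H]2CC(=O)c3c(cc(OC)c(OC)c3OC)O2)cc(OC)c1OC | target

## Step count and risks
Total steps: 4. Longest linear sequence: 4 (1 → 2 → 5 → 11 → 13).

**Step 3.**
- Risk: the aryl anion may be protonated before the acyl shift, which gives only the aryl ester. Phenolate 9 may also be arylated by a second aryne.
- Fallback: it sets out from 1, avoids aryne chemistry, and comes back at 11.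
- Ortho-acylation of 1 with Ac2O and BF3·OEt2 at 90 °C gives 1-(6-hydroxy-2,3,4-trimethoxyphenyl)ethanone F1.
- Heating with N,N-dimethylformamide dimethyl acetal gives (E)-3-(dimethylamino)-1-(6-hydroxy-2,3,4-trimethoxyphenyl)prop-2-en-1-one F2.
- HCl in CH2Cl2 closes F2 to 11.

**Step 4.**
- Risk: the peri 5-OMe group and the electron-rich chromone may slow the insertion, protodeboronation of 12 competes, and the ee on this substrate is untested.
- Fallback: it sets out from 2, brings the stereocentre in from a hydrogenation instead of creating it on the chromone, and comes back at 13.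
- Commercial ethyl 3-oxo-3-(3,4,5-trimethoxyphenyl)propanoate is hydrogenated with RuCl2[(S)-BINAP] and H2 in EtOH to ethyl (R)-3-hydroxy-3-(3,4,5-trimethoxyphenyl)propanoate F4.
- MeNH(OMe)·HCl and i-PrMgCl convert it into (R)-3-hydroxy-N-methoxy-N-methyl-3-(3,4,5-trimethoxyphenyl)propanamide F5.
- Mitsunobu etherification with phenol 2 (PPh3, DIAD, toluene, 0 °C) inverts the carbinol carbon. It gives (S)-3-(2-bromo-3,4,5-trimethoxyphenoxy)-N-methoxy-N-methyl-3-(3,4,5-trimethoxyphenyl)propanamide F6.
- n-BuLi at −78 °C triggers a Parham-type cyclisation: bromine–lithium exchange, then attack on the Weinreb amide. This closes ring C to 13 without touching C2.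

**Step 2.**
- Risk: the silyl shift into the crowded position between two oxygens may be incomplete, and the hindered phenolate may triflate poorly.
- Fallback: it sets out from 2, needs neither 5 nor an aryne, and comes back at 11.
- Acylation of 2 with (E)-3-ethoxyacryloyl chloride and Et3N gives 2-bromo-3,4,5-trimethoxyphenyl (E)-3-ethoxyacrylate F3.
- n-BuLi in THF at −100 °C then causes bromine–lithium exchange and an anionic ortho-Fries O→C acyl shift.
- On warming, the phenolate closes onto the β-carbon and loses ethoxide to give 11.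

## Further compounds
F1 | step 3 | 1-(6-hydroxy-2,3,4-trimethoxyphenyl)ethanone | CC(=O)c1c(O)cc(OC)c(OC)c1OC
F2 | step 3 | (E)-3-(dimethylamino)-1-(6-hydroxy-2,3,4-trimethoxyphenyl)prop-2-en-1-one | CN(C)/C=C/C(=O)c1c(O)cc(OC)c(OC)c1OC
F3 | step 2 | 2-bromo-3,4,5-trimethoxyphenyl (E)-3-ethoxyacrylate | CCO/C=C/C(=O)Oc1cc(OC)c(OC)c(OC)c1Br
F4 | step 4 | ethyl (R)-3-hydroxy-3-(3,4,5-trimethoxyphenyl)propanoate | COc1cc([C@H](O)CC(=O)OCC)cc(OC)c1OC
F5 | step 4 | (R)-3-hydroxy-N-methoxy-N-methyl-3-(3,4,5-trimethoxyphenyl)propanamide | COc1cc([C@H](O)CC(=O)N(C)OC)cc(OC)c1OC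
F6 | step 4 | (S)-3-(2-bromo-3,4,5-trimethoxyphenoxy)-N-methoxy-N-methyl-3-(3,4,5-trimethoxyphenyl)propanamide | COc1cc([C@H](CC(=O)N(C)OC)Oc2cc(OC)c(OC)c(OC)c2Br)cc(OC)c1OC
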